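## Retrosynthetic overview

1. Ring C (the C11a–O bond) is closed last from a (3S,4S)-cis-2'-hydroxyisoflavan-4-ol; the mandatory cis ring fusion lets C6a dictate C11a.
2. Both stereocentres come from one Ru-catalysed asymmetric transfer hydrogenation of the isoflavone (C2=C3 reduction, then dynamic kinetic resolution at the ketone).
3. Ring B (the isoflavone) comes from a 2'-hydroxychalcone by oxidative 1,2-aryl shift and acid cyclisation.
4. The key C–C bond (future C6–C6a) is made by an intermolecular Claisen–Schmidt aldol condensation of the ring A methyl ketone with the ring D aldehyde.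
5. The dimethylchroman ring is built first on phloroacetophenone (C-prenylation, para-O-benzylation, acid cyclisation). Ring order: chroman, then B, then C.

Assumption: the SMILES denotes the cis-fused (6aS,11aS) pterocarpan, the series enantiomeric to (−)-medicarpin; the target is described in pterocarpan numbering and the tricyclic intermediates in pyrano[2,3-f]chromene numbering.

## Route

Step 1
Reactants: 1 1-(2,4,6-trihydroxyphenyl)ethan-1-one (phloroacetophenone, dried); 2 1-bromo-3-methylbut-2-ene (prenyl bromide)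
Product: 3 1-[2,4,6-trihydroxy-3-(3-methylbut-2-en-1-yl)phenyl]ethan-1-one
Conditions: DBU (1.0 equiv), THF, 0 °C to rt, 24 h
Reagents that add atoms: prenyl bromide, CC(C)=CCBr
Why: Phenolate C-allylation (Friedel–Crafts-type C-prenylation) of the phloroglucinol nucleus with the soft allylic bromide; C3 and C5 are equivalent, so only one mono-C-prenyl isomer can form.

Step 2
Reactants: 3 1-[2,4,6-trihydroxy-3-(3-methylbut-2-en-1-yl)phenyl]ethan-1-one; 4 benzyl bromide
Product: 5 1-[4-(benzyloxy)-2,6-dihydroxy-3-(3-methylbut-2-en-1-yl)phenyl]ethan-1-one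
Conditions: BnBr (1.05 equiv), K2CO3 (1.1 equiv), acetone, rt, 16 h
Reagents that add atoms: benzyl bromide, BrCc1ccccc1
Why: Williamson etherification selective for the para-OH, the only hydroxyl not hydrogen-bonded to the acetyl group and the most acidic one.

Step 3
Reactants: 5 1-[4-(benzyloxy)-2,6-dihydroxy-3-(3-methylbut-2-en-1-yl)phenyl]ethan-1-one
Product: 6 1-[5-(benzyloxy)-7-hydroxy-2,2-dimethyl-3,4-dihydro-2H-chromen-8-yl]ethan-1-one
Conditions: p-TsOH·H2O (20 mol%), toluene, 70 °C, 4 h
Reagents that add atoms: none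
Why: Acid-catalysed Markovnikov hydroalkoxylation of the prenyl alkene (tertiary cation, six-membered ring closure); with the para-oxygen benzylated the only adjacent free OH is the one ortho to the acetyl, which fixes the chroman regiochemistry.

Step 4
Reactants: 7 2-hydroxy-4-methoxybenzaldehyde; 4 benzyl bromide
Product: 8 2-(benzyloxy)-4-methoxybenzaldehyde
Conditions: BnBr (1.2 equiv), K2CO3 (1.5 equiv), DMF, 60 °C, 4 h
Reagents that add atoms: benzyl bromide, BrCc1ccccc1
Why: Williamson etherification; the benzyl ether blocks the ring D phenol so it cannot capture the acetal carbon during isoflavone formation.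

Step 5
Reactants: 6 1-[5-(benzyloxy)-7-hydroxy-2,2-dimethyl-3,4-dihydro-2H-chromen-8-yl]ethan-1-one; 8 2-(benzyloxy)-4-methoxybenzaldehyde
Product: 10 (E)-1-[5-(benzyloxy)-7-hydroxy-2,2-dimethyl-3,4-dihydro-2H-chromen-8-yl]-3-[2-(benzyloxy)-4-methoxyphenyl]prop-2-en-1-one, via aldol adduct 9 (not isolated)
Conditions: KOH (50% aq, 10 equiv), EtOH, rt, 48 h; then 1 M HCl to pH 4, 0 °C
Reagents that add atoms: none
Why: Claisen–Schmidt aldol condensation of the methyl ketone enolate with the non-enolisable aldehyde, followed by E1cB dehydration to the thermodynamically favoured E-enone; this joins the two fragments through the bond that becomes C6–C6a.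

Step 6
Reactants: 10 the (E)-chalcone from step 5; 11 methanol
Product: 12 racemic 1-[5-(benzyloxy)-7-hydroxy-2,2-dimethyl-3,4-dihydro-2H-chromen-8-yl]-2-[2-(benzyloxy)-4-methoxyphenyl]-3,3-dimethoxypropan-1-one
Conditions: Tl(NO3)3·3H2O (1.1 equiv), MeOH/HC(OMe)3 (3:1), rt, 3 h; filter off TlNO3
Reagents that add atoms: methanol, CO
Why: Oxidative 1,2-aryl migration of a chalcone: trivalent thallium adds to the enone with methanol at the benzylic carbon, the electron-rich 2-benzyloxy-4-methoxyphenyl group shifts to the α-carbon as monovalent thallium leaves, and the oxocarbenium ion is capped by a second methanol (a para-alkoxy migrating ring gives the isoflavone pathway, not aurones).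

Step 7
Reactants: 12 the dimethyl acetal from step 6
Product: 13 5-(benzyloxy)-9-[2-(benzyloxy)-4-methoxyphenyl]-2,2-dimethyl-3,4-dihydro-2H,10H-pyrano[2,3-f]chromen-10-one
Conditions: 10% aq HCl, MeOH/THF, 60 °C, 3 h
Reagents that add atoms: none
Why: Acid ionises the acetal, the ortho phenol captures the oxocarbenium ion and loss of the second methanol gives the chromone ring B (acetal cyclisation–elimination); benzyl ethers and the saturated chroman tolerate these conditions.

Step 8
Reactants: 13 the dibenzyl isoflavone from step 7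
Product: 14 5-hydroxy-9-(2-hydroxy-4-methoxyphenyl)-2,2-dimethyl-3,4-dihydro-2H,10H-pyrano[2,3-f]chromen-10-one
Conditions: H2 (1 atm), 10% Pd/C, EtOAc/MeOH (1:1), rt, about 3 h, stopped at 2 equiv H2
Reagents that add atoms: none
Why: Hydrogenolysis of aryl benzyl ethers over Pd/C is much faster than hydrogenation of the vinylogous-ester C=C of the chromone, so both phenols are freed at the robust isoflavone stage.

Step 9
Reactants: 14 the dihydroxyisoflavone from step 8; 15 tri(propan-2-yl)silyl trifluoromethanesulfonate (TIPSOTf)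
Product: 16 9-{4-methoxy-2-[tri(propan-2-yl)silyloxy]phenyl}-2,2-dimethyl-5-[tri(propan-2-yl)silyloxy]-3,4-dihydro-2H,10H-pyrano[2,3-f]chromen-10-one
Conditions: TIPSOTf (2.5 equiv), 2,6-lutidine (3 equiv), CH2Cl2, 0 °C to rt
Reagents that add atoms: TIPSOTf, CC(C)[Si](OS(=O)(=O)C(F)(F)F)(C(C)C)C(C)C
Why: O-silylation of both phenols; the TIPS ethers stop phenoxide deactivation of the ketone in the next step and can later be removed with fluoride, without the strong acid that the final product would not survive.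

Step 10
Reactants: 16 the bis-TIPS isoflavone from step 9
Product: 18 (9S,10S)-9-{4-methoxy-2-[tri(propan-2-yl)silyloxy]phenyl}-2,2-dimethyl-5-[tri(propan-2-yl)silyloxy]-3,4,9,10-tetrahydro-2H,8H-pyrano[2,3-f]chromen-10-ol, via racemic isoflavanone 17 (not isolated)
Conditions: RuCl[(S,S)-TsDPEN](p-cymene) (3 mol%), HCO2H/Et3N (5:7 molar), EtOAc, 40 °C, 24 h
Reagents that add atoms: none
Why: Asymmetric transfer hydrogenation with dynamic kinetic resolution: the ruthenium hydride first reduces the chromone C=C in conjugate fashion, the isoflavanone racemises at the α-carbon through its enol under Et3N, and the (S,S) catalyst delivers hydride anti to the aryl group to the carbonyl face that gives the S carbinol (the sense it shows with chroman-4-one), so the cis (S,S) alcohol is formed.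

Step 11
Reactants: 18 the (9S,10S)-cis alcohol from step 10
Product: 20 (6aS,11aS)-3-hydroxy-9-methoxy-1-O,2-C-(1,1-dimethylpropane-1,3-diyl)pterocarpan (target CNP0207547.1), via triol 19 (not isolated)
Conditions: TBAF (2.5 equiv), AcOH (2.5 equiv), THF, 0 °C; crude, then PPTS (10 mol%), CH2Cl2, rt
Reagents that add atoms: none
Why: Fluoride desilylation followed by SN1-type intramolecular etherification: mild acid ionises the benzylic alcohol flanked by three ring oxygens, the ring D phenol traps the cation to close ring C, and because only the cis-fused ring system can form, the fixed S centre at C6a sets 11aS.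

## Compound list

1 | 1-(2,4,6-trihydroxyphenyl)ethan-1-one | CC(=O)c1c(O)cc(O)cc1O | starting material
2 | 1-bromo-3-methylbut-2-ene (prenyl bromide) | CC(C)=CCBr | starting material
3 | 1-[2,4,6-trihydroxy-3-(3-methylbut-2-en-1-yl)phenyl]ethan-1-one | CC(=O)c1c(O)cc(O)c(CC=C(C)C)c1O | intermediate
4 | benzyl bromide | BrCc1ccccc1 | starting material
5 | 1-[4-(benzyloxy)-2,6-dihydroxy-3-(3-methylbut-2-en-1-yl)phenyl]ethan-1-one | CC(=O)c1c(O)cc(OCc2ccccc2)c(CC=C(C)C)c1O | intermediate
6 | 1-[5-(benzyloxy)-7-hydroxy-2,2-dimethyl-3,4-dihydro-2H-chromen-8-yl]ethan-1-one | CC(=O)c1c(O)cc(OCc2ccccc2)c2CCC(C)(C)Oc12 | intermediate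
7 | 2-hydroxy-4-methoxybenzaldehyde | COc1ccc(C=O)c(O)c1 | starting material
8 | 2-(benzyloxy)-4-methoxybenzaldehyde | COc1ccc(C=O)c(OCc2ccccc2)c1 | intermediate
9 | racemic 1-[5-(benzyloxy)-7-hydroxy-2,2-dimethyl-3,4-dihydro-2H-chromen-8-yl]-3-[2-(benzyloxy)-4-methoxyphenyl]-3-hydroxypropan-1-one (aldol adduct, not isolated) | COc1ccc(C(O)CC(=O)c2c(O)cc(OCc3ccccc3)c3CCC(C)(C)Oc23)c(OCc2ccccc2)c1 | intermediate
10 | (E)-1-[5-(benzyloxy)-7-hydroxy-2,2-dimethyl-3,4-dihydro-2H-chromen-8-yl]-3-[2-(benzyloxy)-4-methoxyphenyl]prop-2-en-1-one (chalcone) | COc1ccc(/C=C/C(=O)c2c(O)cc(OCc3ccccc3)c3CCC(C)(C)Oc23)c(OCc2ccccc2)c1 | intermediate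
11 | methanol | CO | starting material
12 | racemic 1-[5-(benzyloxy)-7-hydroxy-2,2-dimethyl-3,4-dihydro-2H-chromen-8-yl]-2-[2-(benzyloxy)-4-methoxyphenyl]-3,3-dimethoxypropan-1-one | COC(OC)C(c1ccc(OC)cc1OCc1ccccc1)C(=O)c1c(O)cc(OCc2ccccc2)c2CCC(C)(C)Oc12 | intermediate
13 | 5-(benzyloxy)-9-[2-(benzyloxy)-4-methoxyphenyl]-2,2-dimethyl-3,4-dihydro-2H,10H-pyrano[2,3-f]chromen-10-one (isoflavone: C=O at C10, aryl at C9, CMe2 at C2 next to O1) | O=C1C(c2ccc(OC)cc2OCc2ccccc2)=COc2cc(OCc3ccccc3)c3CCC(C)(C)Oc3c12 | intermediate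
14 | 5-hydroxy-9-(2-hydroxy-4-methoxyphenyl)-2,2-dimethyl-3,4-dihydro-2H,10H-pyrano[2,3-f]chromen-10-one | O=C1C(c2ccc(OC)cc2O)=COc2cc(O)c3CCC(C)(C)Oc3c12 | intermediate
15 | tri(propan-2-yl)silyl trifluoromethanesulfonate (TIPSOTf) | CC(C)[Si](OS(=O)(=O)C(F)(F)F)(C(C)C)C(C)C | starting material
16 | 9-{4-methoxy-2-[tri(propan-2-yl)silyloxy]phenyl}-2,2-dimethyl-5-[tri(propan-2-yl)silyloxy]-3,4-dihydro-2H,10H-pyrano[2,3-f]chromen-10-one | O=C1C(c2ccc(OC)cc2O[Si](C(C)C)(C(C)C)C(C)C)=COc2cc(O[Si](C(C)C)(C(C)C)C(C)C)c3CCC(C)(C)Oc3c12 | intermediate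
17 | racemic 9-{4-methoxy-2-[tri(propan-2-yl)silyloxy]phenyl}-2,2-dimethyl-5-[tri(propan-2-yl)silyloxy]-3,4,8,9-tetrahydro-2H,10H-pyrano[2,3-f]chromen-10-one (isoflavanone, not isolated) | O=C1C(c2ccc(OC)cc2O[Si](C(C)C)(C(C)C)C(C)C)COc2cc(O[Si](C(C)C)(C(C)C)C(C)C)c3CCC(C)(C)Oc3c12 | intermediate
18 | (9S,10S)-9-{4-methoxy-2-[tri(propan-2-yl)silyloxy]phenyl}-2,2-dimethyl-5-[tri(propan-2-yl)silyloxy]-3,4,9,10-tetrahydro-2H,8H-pyrano[2,3-f]chromen-10-ol (cis; aryl and OH on the same face) | COc1ccc(c(O[Si](C(C)C)(C(C)C)C(C)C)c1)[C@H]1COc2cc(O[Si](C(C)C)(C(C)C)C(C)C)c3CCC(C)(C)Oc3c2[C@H]1O | intermediate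
19 | (9S,10S)-9-(2-hydroxy-4-methoxyphenyl)-2,2-dimethyl-3,4,9,10-tetrahydro-2H,8H-pyrano[2,3-f]chromene-5,10-diol (triol, not isolated) | COc1ccc(c(O)c1)[C@H]1COc2cc(O)c3CCC(C)(C)Oc3c2[C@H]1O | intermediate
20 | (6aS,11aS)-3-hydroxy-9-methoxypterocarpan with an O–C(CH3)2–CH2–CH2 bridge from O-1 to C-2, cis-fused (CNP0207547.1) | COc1ccc2c(c1)O[C@@H]1c3c(cc(O)c4c3OC(C)(C)CC4)OC[C@H]21 | target

## Step count and risks

Total steps: 11. Longest linear sequence: 10 steps (steps 1, 2, 3, 5, 6, 7, 8, 9, 10, 11); step 4 is the one-step side branch.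

**Steps most likely to fail**

1. Step 10 (one-pot conjugate reduction and dynamic kinetic resolution on a hindered, electron-rich chromone). The conjugate reduction may stall, or the acid-sensitive benzylic alcohol may ionise in the formate medium.
   Fallback, setting out from 14 and coming back at 18: saturate the chromone C=C heterogeneously before protection with Pd/C and HCO2NH4 in refluxing MeOH, giving racemic 5-hydroxy-9-(2-hydroxy-4-methoxyphenyl)-2,2-dimethyl-3,4,8,9-tetrahydro-2H,10H-pyrano[2,3-f]chromen-10-one F4. Silylate both phenols (TIPSCl, imidazole, DMF) to give 17 as an isolated compound. The ruthenium catalyst of step 10 then only has to perform the ketone reduction with dynamic kinetic resolution to reach 18.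

2. Step 6 (oxidative aryl shift). Competing oxidation of the free chelated phenol or aurone formation could lower the yield.
   Fallback, setting out from 10 and coming back at 13: cyclise the chalcone by intramolecular oxa-Michael addition (NaOAc, EtOH, reflux) to racemic 5-(benzyloxy)-8-[2-(benzyloxy)-4-methoxyphenyl]-2,2-dimethyl-3,4,8,9-tetrahydro-2H,10H-pyrano[2,3-f]chromen-10-one F3, a flavanone in which the phenol is tied up. Then effect the oxidative 2,3-aryl migration of the flavanone with PhI(OH)OTs in MeCN at reflux, which gives isoflavone 13 directly.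

3. Step 2 (mono-benzylation next to the prenyl group). Over-alkylation or reaction at a chelated OH would erode the regiocontrol on which step 3 depends.
   Fallback, setting out from 3 and coming back at 6: benzylate twice (BnBr 2.2 equiv, K2CO3, DMF), which leaves free only the hindered chelated OH beside the prenyl group, giving 1-[4,6-bis(benzyloxy)-2-hydroxy-3-(3-methylbut-2-en-1-yl)phenyl]ethan-1-one F1. Cyclise with p-TsOH as in step 3 to 1-[5,7-bis(benzyloxy)-2,2-dimethyl-3,4-dihydro-2H-chromen-8-yl]ethan-1-one F2. Then remove only the benzyl ether ortho to the acetyl by chelation-controlled cleavage with BCl3 (1.1 equiv, CH2Cl2, −78 °C) to give 6.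

## Further compounds

F1 | step 2 | 1-[4,6-bis(benzyloxy)-2-hydroxy-3-(3-methylbut-2-en-1-yl)phenyl]ethan-1-one | CC(=O)c1c(O)c(CC=C(C)C)c(OCc2ccccc2)cc1OCc1ccccc1
F2 | step 2 | 1-[5,7-bis(benzyloxy)-2,2-dimethyl-3,4-dihydro-2H-chromen-8-yl]ethan-1-one | CC(=O)c1c(OCc2ccccc2)cc(OCc2ccccc2)c2CCC(C)(C)Oc12
F3 | step 6 | racemic 5-(benzyloxy)-8-[2-(benzyloxy)-4-methoxyphenyl]-2,2-dimethyl-3,4,8,9-tetrahydro-2H,10H-pyrano[2,3-f]chromen-10-one | O=C1CC(c2ccc(OC)cc2OCc2ccccc2)Oc2cc(OCc3ccccc3)c3CCC(C)(C)Oc3c12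
F4 | step 10 | racemic 5-hydroxy-9-(2-hydroxy-4-methoxyphenyl)-2,2-dimethyl-3,4,8,9-tetrahydro-2H,10H-pyrano[2,3-f]chromen-10-one | O=C1C(c2ccc(OC)cc2O)COc2cc(O)c3CCC(C)(C)Oc3c12
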